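**Assumption:** Giganteone A has no stereocentre, and its biaryl axis carries only two ortho substituents (one alkyl, one OH), so it rotates freely. The molecule is achiral, and "single enantiomer" imposes no stereochemical task.

## Retrosynthetic overview

1. Giganteone A ⇒ its tetra-O-methyl ether 15 by global O-demethylation.
2. 15 ⇒ biaryl C–C bond (the new step): conjugate C-arylation of o-quinone 14 (from catechol 7) by free 2-acylresorcinol 13. These are two complementarily masked malabaricone C units.
3. Each unit ⇒ aryl ketone C–C bond: a 2-lithioresorcinol diether (OMe or OMOM) plus a 9-arylnonanoyl Weinreb amide (4 or 9).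
4. 4 and 9 ⇒ B-alkyl Suzuki coupling of one common amide, N-methoxy-N-methylnon-8-enamide 2, with a 4-bromocatechol diether (OBn or OMe).
5. No ring is constructed; all four benzene rings are purchased. Assembly order: chain–catechol ring, then resorcinol ketone, then biaryl bond.

## Route

**Step 1**
Reactants: 1, non-8-enoic acid
Product: 2, N-methoxy-N-methylnon-8-enamide
Conditions: CDI, CH2Cl2, rt, 1 h; then MeNHOMe·HCl, rt, 12 h
Reagents that add atoms: N,O-dimethylhydroxylamine hydrochloride, CNOC.Cl
Why: Weinreb amide formation through the acyl imidazolide; the terminal alkene is inert.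

**Step 2**
Reactants: 2, N-methoxy-N-methylnon-8-enamide; 3, 1,2-bis(benzyloxy)-4-bromobenzene
Product: 4, 9-[3,4-bis(benzyloxy)phenyl]-N-methoxy-N-methylnonanamide
Conditions: 9-BBN, THF, 0 °C → rt; then 3, Pd(dppf)Cl2 (3 mol %), aq K3PO4, DMF, 60 °C
Reagents that add atoms: none
Why: Anti-Markovnikov hydroboration followed by B-alkyl Suzuki–Miyaura coupling gives the saturated C9 tether directly, and the tertiary amide and benzyl ethers tolerate 9-BBN and aqueous phosphate.

**Step 3**
Reactants: 5, 1,3-dimethoxybenzene; 4, 9-[3,4-bis(benzyloxy)phenyl]-N-methoxy-N-methylnonanamide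
Product: 6, 9-[3,4-bis(benzyloxy)phenyl]-1-(2,6-dimethoxyphenyl)nonan-1-one
Conditions: 5 (1.5 equiv), n-BuLi (1.4 equiv), THF, 0 °C → rt, 2 h; then 4, −78 → 0 °C; aq NH4Cl
Reagents that add atoms: none
Why: Directed ortho-lithiation between the two OMe groups, then Weinreb ketone synthesis; the chelated tetrahedral intermediate prevents over-addition, and the excess arene consumes all n-BuLi so the benzyl ethers are not deprotonated.

**Step 4**
Reactants: 6, 9-[3,4-bis(benzyloxy)phenyl]-1-(2,6-dimethoxyphenyl)nonan-1-one
Product: 7, 9-(3,4-dihydroxyphenyl)-1-(2,6-dimethoxyphenyl)nonan-1-one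
Conditions: H2 (1 atm), 10% Pd/C, EtOAc/MeOH, rt
Reagents that add atoms: none
Why: Hydrogenolysis of the benzyl ethers frees only the catechol; the di-ortho-substituted, twisted aryl ketone and the methyl ethers are untouched under these mild conditions.

**Step 5**
Reactants: 2, N-methoxy-N-methylnon-8-enamide; 8, 4-bromo-1,2-dimethoxybenzene
Product: 9, 9-(3,4-dimethoxyphenyl)-N-methoxy-N-methylnonanamide
Conditions: 9-BBN, THF, 0 °C → rt; then 8, Pd(dppf)Cl2 (3 mol %), aq K3PO4, DMF, 60 °C
Reagents that add atoms: none
Why: Same hydroboration/B-alkyl Suzuki–Miyaura coupling as step 2, run on the common amide 2.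

**Step 6**
Reactants: 10, resorcinol
Product: 11, 1,3-bis(methoxymethoxy)benzene
Conditions: NaH, DMF, 0 °C; MOMCl, 0 °C → rt
Reagents that add atoms: chloromethyl methyl ether (MOMCl), COCCl
Why: Williamson-type O-alkylation of the bis-phenoxide installs acid-labile groups that also direct lithiation.

**Step 7**
Reactants: 11, 1,3-bis(methoxymethoxy)benzene; 9, 9-(3,4-dimethoxyphenyl)-N-methoxy-N-methylnonanamide
Product: 12, 1-[2,6-bis(methoxymethoxy)phenyl]-9-(3,4-dimethoxyphenyl)nonan-1-one
Conditions: 11 (1.5 equiv), n-BuLi (1.4 equiv), THF, 0 °C → rt, 1 h; then 9, −78 → 0 °C; aq NH4Cl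
Reagents that add atoms: none
Why: Directed ortho-metalation at C2, doubly activated by the two OMOM groups, followed by Weinreb ketone synthesis.

**Step 8**
Reactants: 12, 1-[2,6-bis(methoxymethoxy)phenyl]-9-(3,4-dimethoxyphenyl)nonan-1-one
Product: 13, 1-(2,6-dihydroxyphenyl)-9-(3,4-dimethoxyphenyl)nonan-1-one
Conditions: 3 M HCl, MeOH, 50 °C
Reagents that add atoms: none
Why: Acid-catalysed acetal methanolysis removes both MOM groups, while the aryl methyl ethers and the ketone are stable.

**Step 9**
Reactants: 7, 9-(3,4-dihydroxyphenyl)-1-(2,6-dimethoxyphenyl)nonan-1-one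
Product: 14, 4-[9-(2,6-dimethoxyphenyl)-9-oxononyl]cyclohexa-3,5-diene-1,2-dione (o-quinone; not isolated, cold solution used at once)
Conditions: Ag2O (3 equiv), Na2SO4, CH2Cl2, −20 °C, dark, 20 min; cold filtration through Celite under Ar
Reagents that add atoms: none
Why: Two-electron catechol-to-o-quinone oxidation with a heterogeneous oxidant that is filtered off, so no oxidant reaches the coupling step; low temperature and immediate use limit quinone dimerisation and quinone-methide tautomerisation.

**Step 10 (key new step)**
Reactants: 14, o-quinone from step 9 (1.0 equiv, added by syringe pump over 1 h); 13, 1-(2,6-dihydroxyphenyl)-9-(3,4-dimethoxyphenyl)nonan-1-one (2.0 equiv, excess recovered)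
Product: 15, tetra-O-methyl giganteone A, 1-(2,6-dimethoxyphenyl)-9-{2-[3-(9-(3,4-dimethoxyphenyl)nonanoyl)-2,4-dihydroxyphenyl]-4,5-dihydroxyphenyl}nonan-1-one
Conditions: (PhO)2P(O)OH (10 mol %), 4 Å MS, CH2Cl2, −40 → −10 °C, Ar; then aq Na2S2O4 quench
Reagents that add atoms: none
Why: Proposed new method: phosphoric-acid-catalysed conjugate C-arylation of a 4-alkyl-o-benzoquinone by a 2-acylresorcinol, where the P–OH hydrogen-bonds to the quinone C=O that is β-related to the only unsubstituted 1,4-acceptor carbon (the ring carbon ortho to the alkyl chain) while the P=O binds a phenolic OH of 13, so that C3 of 13 (ortho to one OH, para to the other, and equivalent to C5 by symmetry) attacks that carbon in an organised bifunctional transition state, and two tautomerisations then restore both arenes to give the aryl-catechol with no change in oxidation level; only the free phenol of 13 can be activated this way, so the O-methylated rings of 13 and 14 should not compete, slow addition of 14 into excess 13 suppresses product/quinone redox exchange and double arylation, and dithionite returns any over-oxidised product to the catechol; the closest known reaction type is Brønsted-acid-catalysed arylation of p-quinones and quinone ketals by naphthols and electron-rich phenols, together with the biomimetic addition of phloroglucinol-type arenes to catechol-derived o-quinones, neither of which has been shown for a 4-alkyl-o-quinone with an acyl-deactivated resorcinol.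

**Step 11**
Reactants: 15, tetra-O-methyl giganteone A
Product: 16, giganteone A
Conditions: BBr3 (12 equiv), CH2Cl2, −78 °C → rt, 12 h; MeOH then degassed H2O; reverse-phase purification under Ar
Reagents that add atoms: none
Why: Lewis-acid ether cleavage removes all four methyl ethers (two ketone-chelated, two veratrole-type); the biaryl has only one ortho OH, so dibenzofuran formation is not possible, and no stereocentre exists to scramble.

## Compound list

1 | non-8-enoic acid | C=CCCCCCCC(=O)O | starting material
2 | N-methoxy-N-methylnon-8-enamide | C=CCCCCCCC(=O)N(C)OC | intermediate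
3 | 1,2-bis(benzyloxy)-4-bromobenzene | Brc1ccc(OCc2ccccc2)c(OCc2ccccc2)c1 | starting material
4 | 9-[3,4-bis(benzyloxy)phenyl]-N-methoxy-N-methylnonanamide | CON(C)C(=O)CCCCCCCCc1ccc(OCc2ccccc2)c(OCc2ccccc2)c1 | intermediate
5 | 1,3-dimethoxybenzene | COc1cccc(OC)c1 | starting material
6 | 9-[3,4-bis(benzyloxy)phenyl]-1-(2,6-dimethoxyphenyl)nonan-1-one | COc1cccc(OC)c1C(=O)CCCCCCCCc1ccc(OCc2ccccc2)c(OCc2ccccc2)c1 | intermediate
7 | 9-(3,4-dihydroxyphenyl)-1-(2,6-dimethoxyphenyl)nonan-1-one | COc1cccc(OC)c1C(=O)CCCCCCCCc1ccc(O)c(O)c1 | intermediate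
8 | 4-bromo-1,2-dimethoxybenzene | COc1ccc(Br)cc1OC | starting material
9 | 9-(3,4-dimethoxyphenyl)-N-methoxy-N-methylnonanamide | CON(C)C(=O)CCCCCCCCc1ccc(OC)c(OC)c1 | intermediate
10 | resorcinol | Oc1cccc(O)c1 | starting material
11 | 1,3-bis(methoxymethoxy)benzene | COCOc1cccc(OCOC)c1 | intermediate
12 | 1-[2,6-bis(methoxymethoxy)phenyl]-9-(3,4-dimethoxyphenyl)nonan-1-one | COCOc1cccc(OCOC)c1C(=O)CCCCCCCCc1ccc(OC)c(OC)c1 | intermediate
13 | 1-(2,6-dihydroxyphenyl)-9-(3,4-dimethoxyphenyl)nonan-1-one | O=C(CCCCCCCCc1ccc(OC)c(OC)c1)c1c(O)cccc1O | intermediate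
14 | 4-[9-(2,6-dimethoxyphenyl)-9-oxononyl]cyclohexa-3,5-diene-1,2-dione | COc1cccc(OC)c1C(=O)CCCCCCCCC1=CC(=O)C(=O)C=C1 | intermediate
15 | tetra-O-methyl giganteone A | COc1cccc(OC)c1C(=O)CCCCCCCCc1cc(O)c(O)cc1-c1ccc(O)c(C(=O)CCCCCCCCc2ccc(OC)c(OC)c2)c1O | intermediate
16 | giganteone A (achiral; no stereodescriptors) | O=C(CCCCCCCCc1cc(O)c(O)cc1-c1ccc(O)c(C(=O)CCCCCCCCc2ccc(O)c(O)c2)c1O)c1c(O)cccc1O | target

## Summary

**Total step count:** 11

**Longest linear sequence:** 7 steps (1 → 2 → 4 → 6 → 7 → 14 → 15 → 16)

**Three steps most likely to fail**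

1. **Step 10 (proposed new coupling).** Risks: low nucleophilicity of the acyl-resorcinol, O-arylation, redox exchange, and decay of the quinone from step 9.
   Fallback (known chemistry): Suzuki–Miyaura biaryl coupling.
   - Brominate 9 with NBS (para to OMe, ortho to the chain), add 2,6-dimethoxyphenyllithium at −78 °C, then Miyaura-borylate to the aryl-Bpin.
   - Iodinate 13 at C3 (I2, NaHCO3) and O-methylate.
   - Cross-couple (Pd/SPhos, K3PO4), then cleave all six methyl ethers with BBr3.

2. **Step 11 (global BBr3 demethylation of an air-sensitive tetraphenol).** Risks: incomplete cleavage or oxidative decomposition.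
   Fallback: change the protecting-group strategy so the endgame is neutral hydrogenolysis (H2, Pd/C).
   - Unit A resorcinol as benzyl ethers, via Br/Li exchange of 2-bromo-1,3-bis(benzyloxy)benzene.
   - Unit A catechol as a bis-TBS ether, removed with fluoride before oxidation.
   - Unit B catechol as benzyl ethers, using 3 in place of 8.

3. **Step 7 (and its twin, step 3): hindered 2,6-dioxygenated aryllithium plus Weinreb amide.** Risks: sluggish addition, or demethoxylation of the amide by the basic aryllithium.
   Fallback: a two-stage redox route. Reduce the Weinreb amide to the aldehyde (DIBAL-H), add the aryllithium to the aldehyde, and oxidise the benzylic carbinol to the ketone (Dess–Martin periodinane).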